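The only stereocentre of the butenolide ring (O1, C2, C3, C4, C5) is C5, an allylic carbinol carbon next to the C3=C4 alkene. The route therefore disconnects C5–O1 and O1–C2 together. Oxygen is moved from a tertiary C3 carbinol to C5 by a suprafacial rhenium-catalysed 1,3-shift, and the new hydroxyl closes the lactone on the C2 ester in the same flask, so C5 is set from the C3 centre of (R)-citramalic acid. The precursor is a Z-alkylidene citramalate diester (C2 methyl ester, C4 tert-butyl ester, free C3–OH) whose chain ends in a dioxolane-masked methyl ketone. It comes from a dianion aldol and an E1cB dehydration.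

Key step: step 10

Remarks on the chemistry:
- Lactone numbering O1, C2(=O), C3(CH3), C4(CO2R), C5(H, side chain) is used for the butenolide and for the carbons that become these atoms.
- The C4 carboxyl is carried as a tert-butyl ester instead of a methyl ester, so the last step is a mild acidolysis without base or heat. The carbon skeletons of precursor 14 and product 17 are unchanged.
- Stereochemical check: the target is (S) at C5. (R)-Citramalic acid keeps its spatial arrangement up to (2R,3Z)-14, and the suprafacial shift with the C2 ester inside at C3 converts (2R,3Z)-14 into (S)-17.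

Step 1
Reactants: 1 (R)-citramalic acid
Product: 2 2-[(4R)-2,2,4-trimethyl-5-oxo-1,3-dioxolan-4-yl]acetic acid
Conditions: 2,2-dimethoxypropane, PPTS (cat.), CH2Cl2, rt
Reagents that add atoms: 2,2-dimethoxypropane, COC(C)(C)OC
Why: acetalisation of the α-hydroxy acid closes the five-membered 1,3-dioxolan-4-one in preference to the six-membered alternative, masking the C2 carboxyl and the tertiary hydroxyl and leaving the CH2CO2H free; the stereocentre is not touched.

Step 2
Reactants: 2 2-[(4R)-2,2,4-trimethyl-5-oxo-1,3-dioxolan-4-yl]acetic acid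
Product: 3 tert-butyl 2-[(4R)-2,2,4-trimethyl-5-oxo-1,3-dioxolan-4-yl]acetate
Conditions: tert-butyl 2,2,2-trichloroacetimidate, CH2Cl2/cyclohexane, rt
Reagents that add atoms: tert-butyl 2,2,2-trichloroacetimidate, CC(C)(C)OC(=N)C(Cl)(Cl)Cl
Why: acid-promoted tert-butyl transfer from the trichloroacetimidate esterifies the free carboxylic acid under conditions mild enough for the dioxolanone.

Step 3
Reactants: 3 tert-butyl 2-[(4R)-2,2,4-trimethyl-5-oxo-1,3-dioxolan-4-yl]acetate
Product: 4 4-tert-butyl 1-methyl (2R)-2-hydroxy-2-methylbutanedioate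
Conditions: NaOMe (0.1 equiv), MeOH, 0 °C
Reagents that add atoms: methanol, CO
Why: catalytic methoxide attacks the activated acetal-ester carbonyl (transesterification), releasing acetone and the tertiary alcohol, while the hindered tert-butyl ester is inert at 0 °C.

Step 4
Reactants: 5 ω-pentadecalactone (oxacyclohexadecan-2-one)
Product: 6 15-hydroxy-N-methoxy-N-methylpentadecanamide
Conditions: MeNHOMe·HCl, iPrMgCl, THF, −20 → 0 °C
Reagents that add atoms: N,O-dimethylhydroxylamine hydrochloride, CNOC.Cl
Why: aminolysis of the lactone by the magnesium amide of N,O-dimethylhydroxylamine (Weinreb amide formation) opens the ring to the hydroxy amide.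

Step 5
Reactants: 6 15-hydroxy-N-methoxy-N-methylpentadecanamide
Product: 7 16-hydroxyhexadecan-2-one
Conditions: MeMgBr (3 equiv), THF, 0 °C; aq. NH4Cl
Reagents that add atoms: methylmagnesium bromide, C[Mg]Br
Why: Weinreb ketone synthesis, in which the chelated tetrahedral adduct prevents double addition and releases the methyl ketone on work-up; one equivalent of Grignard reagent is consumed by the hydroxyl.

Step 6
Reactants: 7 16-hydroxyhexadecan-2-one; 8 ethylene glycol
Product: 9 14-(2-methyl-1,3-dioxolan-2-yl)tetradecan-1-ol
Conditions: TsOH (cat.), toluene, Dean–Stark, reflux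
Reagents that add atoms: ethylene glycol (8), OCCO
Why: acid-catalysed ketalisation with azeotropic removal of water protects the ketone as the 1,3-dioxolane, the primary alcohol being a spectator.

Step 7
Reactants: 9 14-(2-methyl-1,3-dioxolan-2-yl)tetradecan-1-ol
Product: 10 14-(2-methyl-1,3-dioxolan-2-yl)tetradecanal
Conditions: Dess–Martin periodinane, pyridine, CH2Cl2, 0 °C → rt
Reagents that add atoms: none
Why: Dess–Martin oxidation under pyridine buffer converts the primary alcohol into the aldehyde without over-oxidation and without acid strong enough to open the dioxolane.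

Step 8
Reactants: 4 4-tert-butyl 1-methyl (2R)-2-hydroxy-2-methylbutanedioate; 10 14-(2-methyl-1,3-dioxolan-2-yl)tetradecanal
Product: 12 4-tert-butyl 1-methyl (2R)-2-hydroxy-3-[1-hydroxy-14-(2-methyl-1,3-dioxolan-2-yl)tetradecyl]-2-methylbutanedioate (diastereomers at C3 and C1′), via dilithium alkoxide enolate 11 (not isolated)
Conditions: 4, LDA (2.2 equiv), THF, −78 → −20 °C; then 10, −78 °C; AcOH/THF quench at −78 °C
Reagents that add atoms: none
Why: Fráter–Seebach-type double deprotonation of the β-hydroxy ester gives alkoxide enolate 11, in which the alkoxide suppresses β-elimination, and aldol addition to the aldehyde forms the C4–C5 bond; the two new stereocentres need no control because both become sp2 in step 9, and the cold acidic quench keeps the aldolate from acylating on the C2 ester.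

Step 9
Reactants: 12 4-tert-butyl 1-methyl (2R)-2-hydroxy-3-[1-hydroxy-14-(2-methyl-1,3-dioxolan-2-yl)tetradecyl]-2-methylbutanedioate
Product: 14 4-tert-butyl 1-methyl (2R,3Z)-2-hydroxy-2-methyl-3-[14-(2-methyl-1,3-dioxolan-2-yl)tetradecylidene]butanedioate, via secondary mesylate 13 (not isolated)
Conditions: MsCl (1.2 equiv), Et3N, CH2Cl2, −20 → 0 °C; then DBU, 0 °C → rt
Reagents that add atoms: none
Why: the secondary hydroxyl should be sulfonylated much faster than the hindered, electron-poor tertiary one, and DBU then effects a stereoconvergent E1cB elimination through the ester enolate that should place the chain away from the fully substituted C3 (allylic 1,3-strain), that is cis to the tert-butyl ester (Z).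

Step 10
Reactants: 14 4-tert-butyl 1-methyl (2R,3Z)-2-hydroxy-2-methyl-3-[14-(2-methyl-1,3-dioxolan-2-yl)tetradecylidene]butanedioate
Product: 17 tert-butyl (2S)-4-methyl-2-[13-(2-methyl-1,3-dioxolan-2-yl)tridecyl]-5-oxo-2,5-dihydrofuran-3-carboxylate, via tertiary perrhenate ester 15 (not isolated), via transposed S-alcohol 16 (not isolated)
Conditions: Ph3SiOReO3 (10 mol%), 5 Å MS, CH2Cl2 or ClCH2CH2Cl, rt → 45 °C
Reagents that add atoms: none
Why: Proposed new method: the tertiary alcohol exchanges onto rhenium(VII) to give perrhenate ester 15, which should undergo a chair-like [3,3] shift that carries oxygen from C3 to C5 across one face of the C3–C4–C5 unit, after which the freed alcohol 16 attacks the cis-placed C2 methyl ester; the closest known reaction type is the rhenium-oxo 1,3-transposition of allylic alcohols with chirality transfer and in situ trapping of the product alcohol, here extended to a tertiary carbinol flanked by two ester groups. The butenolide ring closes by 5-exo-trig acyl substitution (O1–C2 bond), which, together with the tetrasubstituted alkene conjugated to both carbonyls, makes the otherwise reversible shift irreversible. C5 is controlled by the C3 centre through suprafacial transfer: in the Z alkene hydrogen is the inside substituent at C5, and the rotamer with the C2 ester inside at (R)-C3 delivers oxygen to the face that makes C5 (S) and at the same time gives the C3=C4 geometry with C5 cis to C2. The rotamer with methyl inside gives the (R)-alcohol with C5 trans to C2, which cannot cyclise and should return to 14 through the same equilibrium. The step needs a concerted, non-ionising pathway and a geometrically pure Z alkene. The two ester groups disfavour an allyl cation, and the alkene geometry is secured and checked at 14.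

Step 11
Reactants: 17 tert-butyl (2S)-4-methyl-2-[13-(2-methyl-1,3-dioxolan-2-yl)tridecyl]-5-oxo-2,5-dihydrofuran-3-carboxylate
Product: 18 (2S)-4-methyl-5-oxo-2-(14-oxopentadecyl)-2,5-dihydrofuran-3-carboxylic acid (target)
Conditions: TFA/CH2Cl2/H2O (10:10:1), 0 °C → rt
Reagents that add atoms: water, O
Why: trifluoroacetic acid cleaves the tert-butyl ester by alkyl–oxygen (AAL1) fission and, with water, hydrolyses the dioxolane, while the butenolide and the base-sensitive C5 stereocentre are stable to acid at room temperature.

Compound list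
1 | (R)-citramalic acid, (2R)-2-hydroxy-2-methylbutanedioic acid | C[C@@](O)(CC(=O)O)C(=O)O | starting material
2 | 2-[(4R)-2,2,4-trimethyl-5-oxo-1,3-dioxolan-4-yl]acetic acid | C[C@@]1(OC(C)(C)OC1=O)CC(=O)O | intermediate
3 | tert-butyl 2-[(4R)-2,2,4-trimethyl-5-oxo-1,3-dioxolan-4-yl]acetate | C[C@@]1(OC(C)(C)OC1=O)CC(=O)OC(C)(C)C | intermediate
4 | 4-tert-butyl 1-methyl (2R)-2-hydroxy-2-methylbutanedioate | C[C@@](O)(CC(=O)OC(C)(C)C)C(=O)OC | intermediate
5 | ω-pentadecalactone (oxacyclohexadecan-2-one) | O=C1CCCCCCCCCCCCCCO1 | starting material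
6 | 15-hydroxy-N-methoxy-N-methylpentadecanamide | CON(C)C(=O)CCCCCCCCCCCCCCO | intermediate
7 | 16-hydroxyhexadecan-2-one | CC(=O)CCCCCCCCCCCCCCO | intermediate
8 | ethylene glycol | OCCO | starting material
9 | 14-(2-methyl-1,3-dioxolan-2-yl)tetradecan-1-ol | CC1(CCCCCCCCCCCCCCO)OCCO1 | intermediate
10 | 14-(2-methyl-1,3-dioxolan-2-yl)tetradecanal | CC1(CCCCCCCCCCCCCC=O)OCCO1 | intermediate
11 | dilithium alkoxide enolate of 4 (R at the carbinol carbon) | C[C@@]([O-])(C=C([O-])OC(C)(C)C)C(=O)OC.[Li+].[Li+] | intermediate
12 | 4-tert-butyl 1-methyl (2R)-2-hydroxy-3-[1-hydroxy-14-(2-methyl-1,3-dioxolan-2-yl)tetradecyl]-2-methylbutanedioate, diastereomers at C3 and C1′ | CC1(CCCCCCCCCCCCCC(O)C(C(=O)OC(C)(C)C)[C@@](C)(O)C(=O)OC)OCCO1 | intermediate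
13 | 4-tert-butyl 1-methyl (2R)-2-hydroxy-3-[1-(methanesulfonyloxy)-14-(2-methyl-1,3-dioxolan-2-yl)tetradecyl]-2-methylbutanedioate | CC1(CCCCCCCCCCCCCC(OS(C)(=O)=O)C(C(=O)OC(C)(C)C)[C@@](C)(O)C(=O)OC)OCCO1 | intermediate
14 | 4-tert-butyl 1-methyl (2R,3Z)-2-hydroxy-2-methyl-3-[14-(2-methyl-1,3-dioxolan-2-yl)tetradecylidene]butanedioate (chain cis to the tert-butyl ester) | CC1(CCCCCCCCCCCCC/C=C(\C(=O)OC(C)(C)C)[C@@](C)(O)C(=O)OC)OCCO1 | intermediate
15 | perrhenate ester of 14 at the tertiary oxygen (2R,3Z) | CC1(CCCCCCCCCCCCC/C=C(\C(=O)OC(C)(C)C)[C@@](C)(O[Re](=O)(=O)=O)C(=O)OC)OCCO1 | intermediate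
16 | 1-tert-butyl 4-methyl (2E)-2-[(1S)-1-hydroxy-14-(2-methyl-1,3-dioxolan-2-yl)tetradecyl]-3-methylbut-2-enedioate (carbinol carbon cis to the methyl ester) | CC1(CCCCCCCCCCCCC[C@H](O)/C(C(=O)OC(C)(C)C)=C(/C)C(=O)OC)OCCO1 | intermediate
17 | tert-butyl (2S)-4-methyl-2-[13-(2-methyl-1,3-dioxolan-2-yl)tridecyl]-5-oxo-2,5-dihydrofuran-3-carboxylate | CC1(CCCCCCCCCCCCC[C@@H]2OC(=O)C(C)=C2C(=O)OC(C)(C)C)OCCO1 | intermediate
18 | (2S)-4-methyl-5-oxo-2-(14-oxopentadecyl)-2,5-dihydrofuran-3-carboxylic acid | CC(=O)CCCCCCCCCCCCC[C@@H]1OC(=O)C(C)=C1C(=O)O | target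

Total step count: 11. Longest linear sequence: 8 steps (steps 4, 5, 6, 7, 8, 9, 10, 11, from ω-pentadecalactone); the citramalate branch (steps 1–3) joins at step 8.

Steps most likely to fail

1. Step 10. Exchange of the hindered, acceptor-flanked tertiary alcohol onto rhenium may be slow. Forcing the reaction may open an ionising pathway that erodes the transfer of chirality. The liberated methanol may also exchange into the dioxolane. Fallback with known chemistry, setting out from 12 and abandoning the transposition: 12 is warmed with catalytic PPTS in toluene (60 °C), so that the C1′ hydroxyl lactonises on the C2 methyl ester. The γ-lactones that are epimeric at the carbinol carbon are diastereomers because the citramalate centre is still present, and they should be separable on silica. The (2S) series, tert-butyl (2S,4R)-4-hydroxy-4-methyl-5-oxo-2-[13-(2-methyl-1,3-dioxolan-2-yl)tridecyl]oxolane-3-carboxylate F1 (either C3 epimer), is dehydrated without base by Martin sulfurane (CH2Cl2, 0 °C → rt). Loss of the tertiary hydroxyl and the acidic C3 hydrogen gives the conjugated butenolide, and the sequence comes back to the route at 17. C5 is then fixed by separation and not by chirality transfer.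

2. Step 8. The dianion may form incompletely or condense with itself, the aldolate may revert (retro-aldol) or acylate on the C2 ester before the quench, and the aldehyde may be enolised. Fallback, setting out from 10 and replacing the aldol by acylation and reduction: Pinnick oxidation (NaClO2, NaH2PO4, 2-methyl-2-butene, tBuOH/H2O) gives 14-(2-methyl-1,3-dioxolan-2-yl)tetradecanoic acid F2. Carbonyldiimidazole in THF converts it into 1-[14-(2-methyl-1,3-dioxolan-2-yl)tetradecanoyl]imidazole F3. Claisen-type acylation of dianion 11 (from 4, with one further equivalent of LDA, −78 °C) is driven by deprotonation of the product and gives 4-tert-butyl 1-methyl (2R)-2-hydroxy-2-methyl-3-[14-(2-methyl-1,3-dioxolan-2-yl)tetradecanoyl]butanedioate F4. Reduction with NaBH4 (MeOH, −20 °C) returns to the route at 12, either carbinol epimer being usable.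

3. Step 9. The tertiary hydroxyl may compete in the sulfonylation, the elimination may give incomplete control of alkene geometry, and DBU may move the double bond out of conjugation. Fallback, setting out from 12 and using an internal carboxylate in place of the mesylate as leaving group (Stobbe-type ring opening): 12 is lactonised (PPTS cat., toluene, 60 °C) to the mixture of tert-butyl (4R)-4-hydroxy-4-methyl-5-oxo-2-[13-(2-methyl-1,3-dioxolan-2-yl)tridecyl]oxolane-3-carboxylates F5. LiHMDS (2.2 equiv, THF, −78 → 0 °C) forms the ester enolate, which expels the lactone carboxylate to give 4-tert-butyl hydrogen (2R,3Z)-2-hydroxy-2-methyl-3-[14-(2-methyl-1,3-dioxolan-2-yl)tetradecylidene]butanedioate F6. Methylation of the free acid with trimethylsilyldiazomethane (toluene/MeOH, 0 °C) comes back to the route at 14. Any E isomer is removed by chromatography at 14, since the key step needs geometrically pure material.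

Further compounds
F1 | step 10 | tert-butyl (2S,4R)-4-hydroxy-4-methyl-5-oxo-2-[13-(2-methyl-1,3-dioxolan-2-yl)tridecyl]oxolane-3-carboxylate (either C3 epimer) | CC1(CCCCCCCCCCCCC[C@@H]2OC(=O)[C@](C)(O)C2C(=O)OC(C)(C)C)OCCO1
F2 | step 8 | 14-(2-methyl-1,3-dioxolan-2-yl)tetradecanoic acid | CC1(CCCCCCCCCCCCCC(=O)O)OCCO1
F3 | step 8 | 1-[14-(2-methyl-1,3-dioxolan-2-yl)tetradecanoyl]imidazole | CC1(CCCCCCCCCCCCCC(=O)n2ccnc2)OCCO1
F4 | step 8 | 4-tert-butyl 1-methyl (2R)-2-hydroxy-2-methyl-3-[14-(2-methyl-1,3-dioxolan-2-yl)tetradecanoyl]butanedioate | CC1(CCCCCCCCCCCCCC(=O)C(C(=O)OC(C)(C)C)[C@@](C)(O)C(=O)OC)OCCO1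
F5 | step 9 | tert-butyl (4R)-4-hydroxy-4-methyl-5-oxo-2-[13-(2-methyl-1,3-dioxolan-2-yl)tridecyl]oxolane-3-carboxylate (epimers at C2 and C3) | CC1(CCCCCCCCCCCCCC2OC(=O)[C@](C)(O)C2C(=O)OC(C)(C)C)OCCO1
F6 | step 9 | 4-tert-butyl hydrogen (2R,3Z)-2-hydroxy-2-methyl-3-[14-(2-methyl-1,3-dioxolan-2-yl)tetradecylidene]butanedioate | CC1(CCCCCCCCCCCCC/C=C(\C(=O)OC(C)(C)C)[C@@](C)(O)C(=O)O)OCCO1
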